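**Retrosynthetic overview**
1. Target 15 ⇐ bis-MOM ether 14 by mild acid cleavage of the two MOM groups on ring B.
2. 14 ⇐ allylphenol 13 by closing the O1–C2 bond: an enantioselective anti-Markovnikov hydroetherification forms the pyran ring (ring C) and sets C3 in the same step.
3. 13 ⇐ aryl 2-arylallyl ether 12 by aromatic Claisen rearrangement (C4–C4a bond).
4. 12 ⇐ alkenyl bromide 4 + aryl bromide 9 (Suzuki–Miyaura, C3–C1' bond); 4 ⇐ 2,4,6-trihydroxybenzaldehyde by two O-alkylations; 9 ⇐ 4-bromoresorcinol by MOM protection and directed metalation/prenylation.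
5. Ring order: rings A and B are bought as benzenes; ring C is the only ring made (step 7).

**Assumptions**
- Thiol T* is a designed chiral hydrogen-atom donor: 1-[3,5-bis(trifluoromethyl)phenyl]-3-(2'-sulfanyl-1,1'-binaphthalen-2-yl)urea, an arenethiol with a urea hydrogen-bond donor on the neighbouring naphthyl ring.
- The enantiomer of T* that delivers the (3R) product is chosen by trial.

**Route**

Step 1
Reactants: 1 2,4,6-trihydroxybenzaldehyde
Product: 2 2,6-dihydroxy-4-methoxybenzaldehyde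
Conditions: MeI (1.0 equiv), K2CO3 (1.0 equiv), acetone, 0 °C → rt
Reagents that add atoms: iodomethane (MeI), CI
Why: Williamson O-methylation; the 4-OH is the only phenol not hydrogen-bonded to the formyl group and the most acidic, so one equivalent of base and MeI methylates it selectively.

Step 2
Reactants: 2 2,6-dihydroxy-4-methoxybenzaldehyde; 3 2,3-dibromoprop-1-ene
Product: 4 2-[(2-bromoprop-2-en-1-yl)oxy]-6-hydroxy-4-methoxybenzaldehyde
Conditions: K2CO3 (1.1 equiv), acetone, 50 °C
Reagents that add atoms: none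
Why: Williamson etherification by SN2 at the allylic bromide (the vinylic bromide is inert); the two OH groups are equivalent and the one left stays chelated to CHO, which limits bis-alkylation.

Step 3
Reactants: 5 4-bromobenzene-1,3-diol
Product: 6 1-bromo-2,4-bis(methoxymethoxy)benzene
Conditions: NaH (2.2 equiv), MOMCl (2.3 equiv), DMF, 0 °C → rt
Reagents that add atoms: chloromethyl methyl ether (MOMCl), COCCl
Why: O-alkylation of both phenoxides gives MOM acetals, which direct the next lithiation and come off later under mild acid.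

Step 4
Reactants: 6 1-bromo-2,4-bis(methoxymethoxy)benzene; 7 1-bromo-3-methylbut-2-ene
Product: 9 1-bromo-2,4-bis(methoxymethoxy)-3-(3-methylbut-2-en-1-yl)benzene, via aryllithium 8 (not isolated)
Conditions: LiN(i-Pr)2 (1.1 equiv), THF, −78 °C, 1 h; CuBr·SMe2 (10 mol%), then 7, −78 → 0 °C
Reagents that add atoms: lithium diisopropylamide, [Li]N(C(C)C)C(C)C (its Li is found only in 8)
Why: Directed ortho-metalation at the C–H flanked by both OMOM groups (an amide base leaves the C–Br bond alone), then copper-catalysed SN2 allylation by prenyl bromide.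

Step 5
Reactants: 9 1-bromo-2,4-bis(methoxymethoxy)-3-(3-methylbut-2-en-1-yl)benzene; 4 2-[(2-bromoprop-2-en-1-yl)oxy]-6-hydroxy-4-methoxybenzaldehyde
Product: 12 2-({2-[2,4-bis(methoxymethoxy)-3-(3-methylbut-2-en-1-yl)phenyl]prop-2-en-1-yl}oxy)-6-hydroxy-4-methoxybenzaldehyde, via aryllithium 10 (not isolated), via lithium aryltriisopropoxyborate 11 (not isolated)
Conditions: n-BuLi (1.05 equiv), THF, −78 °C; B(Oi-Pr)3, −78 °C → rt; then 4, Pd(OAc)2 (3 mol%), SPhos (6 mol%), aq K3PO4, THF/H2O, 40 °C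
Reagents that add atoms: n-butyllithium, [Li]CCCC (its Li is found only in 10 and 11); triisopropyl borate, CC(C)OB(OC(C)C)OC(C)C (found only in 11)
Why: Br/Li exchange and borate formation, then Suzuki–Miyaura coupling of the lithium triisopropyl arylborate with the alkenyl bromide; oxidative addition at the C(sp2)–Br bond is faster than ionisation of the allyl aryl ether, and the free phenol and aldehyde tolerate aqueous phosphate.

Step 6
Reactants: 12 2-({2-[2,4-bis(methoxymethoxy)-3-(3-methylbut-2-en-1-yl)phenyl]prop-2-en-1-yl}oxy)-6-hydroxy-4-methoxybenzaldehyde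
Product: 13 3-{2-[2,4-bis(methoxymethoxy)-3-(3-methylbut-2-en-1-yl)phenyl]prop-2-en-1-yl}-2,6-dihydroxy-4-methoxybenzaldehyde
Conditions: PhNEt2, 190 °C, sealed tube, 4 h
Reagents that add atoms: none
Why: Aromatic Claisen rearrangement ([3,3]-sigmatropic shift, then tautomerisation); C1 carries CHO, so the allyl unit goes to the only free ortho carbon, and the basic solvent suppresses acid-catalysed Markovnikov ring closure of the product.

Step 7
Reactants: 13 3-{2-[2,4-bis(methoxymethoxy)-3-(3-methylbut-2-en-1-yl)phenyl]prop-2-en-1-yl}-2,6-dihydroxy-4-methoxybenzaldehyde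
Product: 14 (3R)-3-[2,4-bis(methoxymethoxy)-3-(3-methylbut-2-en-1-yl)phenyl]-7-hydroxy-5-methoxy-3,4-dihydro-2H-chromene-8-carbaldehyde
Conditions: 9-mesityl-3,6-di-tert-butyl-10-phenylacridinium tetrafluoroborate (5 mol%), thiol T* (15 mol%, of the sense that gives (3R)-14), 2,6-lutidine (25 mol%), ClCH2CH2Cl (0.02 M), 450 nm LEDs, −20 °C, Ar
Reagents that add atoms: none
Why: Proposed new method: enantioselective photoredox anti-Markovnikov hydroetherification — the excited acridinium oxidises the dialkoxy α-alkylstyrene of ring B to its radical cation, the chelated C2 phenol (helped by lutidine) adds 6-endo to the terminal alkene carbon to form the O1–C2 bond and a tertiary benzylic radical at C3, and the arenethiol T*, docked through its urea to the formyl/phenol edge next to O1, delivers hydrogen to one face in an exothermic, irreversible hydrogen-atom transfer that sets (3R), after which the thiyl radical is reduced by the acridine radical and reprotonated; the closest known reaction type is the racemic acridinium/thiol anti-Markovnikov hydroetherification of alkenols together with peptide-thiol-controlled enantioselective hydrogen-atom transfer in radical alkene hydroamination.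

Step 8
Reactants: 14 (3R)-3-[2,4-bis(methoxymethoxy)-3-(3-methylbut-2-en-1-yl)phenyl]-7-hydroxy-5-methoxy-3,4-dihydro-2H-chromene-8-carbaldehyde
Product: 15 (3R)-3-[2,4-dihydroxy-3-(3-methylbut-2-en-1-yl)phenyl]-7-hydroxy-5-methoxy-3,4-dihydro-2H-chromene-8-carbaldehyde
Conditions: HCl (0.5 M) in MeOH/THF (3:1), 0 °C → rt; aq NaHCO3
Reagents that add atoms: none
Why: Acid-catalysed transacetalisation of both aryl MOM ethers to methanol; the conditions are mild enough to leave the prenyl group uncyclised, and C3 has no pathway to epimerise.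

**Compound list**
1 | 2,4,6-trihydroxybenzaldehyde | O=Cc1c(O)cc(O)cc1O | starting material
2 | 2,6-dihydroxy-4-methoxybenzaldehyde | COc1cc(O)c(C=O)c(O)c1 | intermediate
3 | 2,3-dibromoprop-1-ene | C=C(Br)CBr | starting material
4 | 2-[(2-bromoprop-2-en-1-yl)oxy]-6-hydroxy-4-methoxybenzaldehyde | COc1cc(O)c(C=O)c(OCC(Br)=C)c1 | intermediate
5 | 4-bromobenzene-1,3-diol (4-bromoresorcinol) | Oc1ccc(Br)c(O)c1 | starting material
6 | 1-bromo-2,4-bis(methoxymethoxy)benzene | COCOc1ccc(Br)c(OCOC)c1 | intermediate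
7 | 1-bromo-3-methylbut-2-ene (prenyl bromide) | CC(C)=CCBr | starting material
8 | [3-bromo-2,6-bis(methoxymethoxy)phenyl]lithium | [Li]c1c(OCOC)ccc(Br)c1OCOC | intermediate
9 | 1-bromo-2,4-bis(methoxymethoxy)-3-(3-methylbut-2-en-1-yl)benzene | COCOc1ccc(Br)c(OCOC)c1CC=C(C)C | intermediate
10 | [2,4-bis(methoxymethoxy)-3-(3-methylbut-2-en-1-yl)phenyl]lithium | COCOc1ccc([Li])c(OCOC)c1CC=C(C)C | intermediate
11 | lithium [2,4-bis(methoxymethoxy)-3-(3-methylbut-2-en-1-yl)phenyl]tri(propan-2-yloxy)borate | [Li+].COCOc1ccc([B-](OC(C)C)(OC(C)C)OC(C)C)c(OCOC)c1CC=C(C)C | intermediate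
12 | 2-({2-[2,4-bis(methoxymethoxy)-3-(3-methylbut-2-en-1-yl)phenyl]prop-2-en-1-yl}oxy)-6-hydroxy-4-methoxybenzaldehyde | COc1cc(O)c(C=O)c(OCC(=C)c2ccc(OCOC)c(CC=C(C)C)c2OCOC)c1 | intermediate
13 | 3-{2-[2,4-bis(methoxymethoxy)-3-(3-methylbut-2-en-1-yl)phenyl]prop-2-en-1-yl}-2,6-dihydroxy-4-methoxybenzaldehyde | COc1cc(O)c(C=O)c(O)c1CC(=C)c1ccc(OCOC)c(CC=C(C)C)c1OCOC | intermediate
14 | (3R)-3-[2,4-bis(methoxymethoxy)-3-(3-methylbut-2-en-1-yl)phenyl]-7-hydroxy-5-methoxy-3,4-dihydro-2H-chromene-8-carbaldehyde | COc1cc(O)c(C=O)c2c1C[C@H](c1ccc(OCOC)c(CC=C(C)C)c1OCOC)CO2 | intermediate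
15 | (3R)-3-[2,4-dihydroxy-3-(3-methylbut-2-en-1-yl)phenyl]-7-hydroxy-5-methoxy-3,4-dihydro-2H-chromene-8-carbaldehyde | COc1cc(O)c(C=O)c2c1C[C@H](c1ccc(O)c(CC=C(C)C)c1O)CO2 | target

**Step count and risks**
Total steps: 8. Longest linear sequence: 6 (steps 3, 4, 5, 6, 7, 8, from 4-bromobenzene-1,3-diol).

Steps most likely to fail:

Step 7 (proposed new method). Risks are low enantioselectivity in the hydrogen-atom transfer, oxidation of the ring A phenols in place of the styrene, and thiol–ene loss of T* on the prenyl group. The fallback uses known chemistry only, sets out from 13 and comes back at 14. Both phenols of 13 are silylated (TBSOTf, 2,6-lutidine, CH2Cl2) to give the bis-silyl ether F1. Cobalt-catalysed enantioselective anti-Markovnikov hydroboration of the 1,1-disubstituted aryl alkene (CoCl2 complex of a chiral iminopyridine–oxazoline ligand, NaBHEt3, HBpin 2.5 equiv, THF, rt) sets the (R) centre and also reduces the formyl group, giving the bis-boronate F2, which is not isolated. NaBO3·4H2O oxidises F2 to the diol F3. MnO2 (CH2Cl2) reoxidises only the benzylic alcohol, giving the hydroxy aldehyde F4. Bu4NF/AcOH (THF) removes both silyl groups to give the diphenol F5. Mitsunobu cyclisation of F5 (PPh3, DIAD, THF, 0 °C) closes the O1–C2 bond; only the C2 phenol can reach, so 14 results.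

Step 6 (Claisen rearrangement). Risks are Markovnikov cyclisation of 13 to a 2-methyl-2-aryl-dihydrobenzofuran at 190 °C and thermal loss of MOM groups. The fallback avoids heating and the ether 12 altogether; it sets out from 2, 3 and borate 11 (made from 9 as in step 5) and comes back at 13. Direct C-alkylation of the phloroglucinol-type phenoxide of 2 with 3 (aq KOH, 0 °C → rt; the O-ether 4 is separated) gives 3-(2-bromoprop-2-en-1-yl)-2,6-dihydroxy-4-methoxybenzaldehyde F6. Suzuki–Miyaura coupling of F6 with 11 (Pd(OAc)2, SPhos, aq K3PO4, THF, 40 °C) gives 13.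

Step 5 (one-pot borylation/Suzuki on 4). Risks are ionisation of the allyl aryl ether of 4 or 12 by zerovalent palladium and protodeboronation of the electron-rich borate. The fallback takes 4 out of the palladium step and forms the ether bond last; it sets out from 9 and 2 and comes back at 12. Borate 11 (from 9) is coupled with 2-bromoprop-2-en-1-ol (Pd(OAc)2, SPhos, aq K3PO4, THF, 40 °C) to give 2-[2,4-bis(methoxymethoxy)-3-(3-methylbut-2-en-1-yl)phenyl]prop-2-en-1-ol F7. Mitsunobu etherification of F7 with 2 (1.5 equiv, PPh3, DIAD, THF, 0 °C) gives 12.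

Further compounds
F1 | step 7 | 3-{2-[2,4-bis(methoxymethoxy)-3-(3-methylbut-2-en-1-yl)phenyl]prop-2-en-1-yl}-2,6-bis[(tert-butyldimethylsilyl)oxy]-4-methoxybenzaldehyde | COc1cc(O[Si](C)(C)C(C)(C)C)c(C=O)c(O[Si](C)(C)C(C)(C)C)c1CC(=C)c1ccc(OCOC)c(CC=C(C)C)c1OCOC
F2 | step 7 | 2-[(2R)-2-[2,4-bis(methoxymethoxy)-3-(3-methylbut-2-en-1-yl)phenyl]-3-{2,4-bis[(tert-butyldimethylsilyl)oxy]-6-methoxy-3-[(4,4,5,5-tetramethyl-1,3,2-dioxaborolan-2-yl)oxymethyl]phenyl}propyl]-4,4,5,5-tetramethyl-1,3,2-dioxaborolane | COc1cc(O[Si](C)(C)C(C)(C)C)c(COB2OC(C)(C)C(C)(C)O2)c(O[Si](C)(C)C(C)(C)C)c1C[C@H](c1ccc(OCOC)c(CC=C(C)C)c1OCOC)CB1OC(C)(C)C(C)(C)O1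
F3 | step 7 | (2R)-2-[2,4-bis(methoxymethoxy)-3-(3-methylbut-2-en-1-yl)phenyl]-3-{2,4-bis[(tert-butyldimethylsilyl)oxy]-3-(hydroxymethyl)-6-methoxyphenyl}propan-1-ol | COc1cc(O[Si](C)(C)C(C)(C)C)c(CO)c(O[Si](C)(C)C(C)(C)C)c1C[C@H](c1ccc(OCOC)c(CC=C(C)C)c1OCOC)CO
F4 | step 7 | 3-{(2R)-2-[2,4-bis(methoxymethoxy)-3-(3-methylbut-2-en-1-yl)phenyl]-3-hydroxypropyl}-2,6-bis[(tert-butyldimethylsilyl)oxy]-4-methoxybenzaldehyde | COc1cc(O[Si](C)(C)C(C)(C)C)c(C=O)c(O[Si](C)(C)C(C)(C)C)c1C[C@H](c1ccc(OCOC)c(CC=C(C)C)c1OCOC)CO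
F5 | step 7 | 3-{(2R)-2-[2,4-bis(methoxymethoxy)-3-(3-methylbut-2-en-1-yl)phenyl]-3-hydroxypropyl}-2,6-dihydroxy-4-methoxybenzaldehyde | COc1cc(O)c(C=O)c(O)c1C[C@H](c1ccc(OCOC)c(CC=C(C)C)c1OCOC)CO
F6 | step 6 | 3-(2-bromoprop-2-en-1-yl)-2,6-dihydroxy-4-methoxybenzaldehyde | COc1cc(O)c(C=O)c(O)c1CC(Br)=C
F7 | step 5 | 2-[2,4-bis(methoxymethoxy)-3-(3-methylbut-2-en-1-yl)phenyl]prop-2-en-1-ol | OCC(=C)c1ccc(OCOC)c(CC=C(C)C)c1OCOC
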